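Numbering used throughout: coumarin atoms O1, C2, C3, C4, C4a, C5–C8, C8a; ring A is the benzenoid ring, ring B the lactone ring, ring C the dihydropyranone (O1′, C2′ bearing CH3, C3′, C4′ carbonyl, C5′, C6′ bonded to C3).

## The problem

The target 28 is a 2H-chromen-2-one whose ring A is substituted at every carbon: a 3-hydroxybutan-2-yl group at C5, methyl at C6, hydroxyl at C7, methyl at C8. C3 is joined by a single bond to C6′ of a 2-methyl-2,3-dihydro-4H-pyran-4-one (ring C). There are three stereocentres: the benzylic carbon (R) and the adjacent carbinol carbon (S) of the side chain, in a threo relationship, and C2′ (R) in ring C. The side-chain pair can be set together, but the flat coumarin places C2′ too far away for either element to control the other, so two independent sources of chirality are needed. The hard bond is C5–benzylic carbon: a secondary alkyl group must be attached, with a defined configuration, to an arene carbon flanked by a methyl group and the future C4a substituent. Friedel–Crafts chemistry offers no stereocontrol here, and secondary alkyl–metal cross-coupling risks β-hydride elimination and chain isomerisation. Several functions will not tolerate rough treatment. Ring C is a β-alkoxy enone that base can open by retro-oxa-Michael reaction with loss of C2′. The coumarin is a lactone and a conjugate acceptor at C4. The carbinol β to an electron-rich arene can ionise with aryl participation under strong Lewis acids. The feature that opens the route is that the ring A oxygens on C7 and C8a are both meta to C5 and ortho/para to C4a. In a precursor where C4a is still C–H, an electrophile adds at C4a and places positive charge on C5, so a group held on boron at C5 can migrate onto carbon without a transition metal and with retention.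

## Retrosynthesis

**Ring C.** The enol-ether bond O1′–C6′ of 28 is cut, giving the open δ-hydroxy β-diketone 27 and, with both secondary alcohols silylated, its precursor 26. Only the six-membered closure is possible for this chain. Making ring C last means it never meets base, and the acid that closes it also removes both silyl ethers. The forward step must cleave two secondary silyl ethers and dehydrate a hemiketal under mild acid.

**Ring B.** C3=C4 and O1–C2 of 26 are cut, giving salicylaldehyde 15 and 4-hydroxy-2-pyrone 24. The pyrone serves as a masked 3,5-dioxo acid with a single nucleophilic carbon, which an open-chain diketo ester with two acidic methylenes would not offer. Knoevenagel condensation at the pyrone C3, followed by attack of the ortho phenol on the pyrone lactone, gives the coumarin and releases the β-diketone chain in one operation. The forward reaction must tolerate an aldehyde flanked by a hydroxyl and a branched alkyl group.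

**Pyrone.** 24 comes from keto-dioxinone 22 by thermal loss of the acetonide and acylketene cyclisation. 22 comes from C-acylation of the dienolate of dioxinone 19 with silylated acid 18, made from (R)-3-hydroxybutanoic acid 16. C2′ is therefore bought, and no selectivity is asked of any step.

**Formyl group and phenol protection.** The C4a–CHO bond of 15 is cut to resorcinol 14; C4a is the only free ring position, so no regiochemical question arises, but ortho-formylation needs the free phenol. 14 is unmasked from bis-benzyl ether 13 by hydrogenolysis, which leaves the silyl ether and both stereocentres alone. Methyl ethers were rejected. Thiolate cleavage of a resorcinol dimethyl ether tends to stop after one methyl group. A Lewis acid strong enough to take both would strip the silyl ether and expose the β-aryl carbinol to ionisation.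

**Key disconnection.** The C5–benzylic bond of 13 is cut to aryl bromide 5 and secondary boronic ester 10. Against a cuprate–epoxide opening (which delivers the erythro series) or a cross-coupling, this cut transfers an already complete, enantiopure threo side chain in one stereoretentive step. The aryl partner is reduced to a symmetric-looking pentasubstituted bromobenzene. The forward reaction asks the aryllithium to add to a hindered boronic ester, and the electrophile to attack the ring at the lone C–H carbon.

**Boronic ester.** In 10 the B–C–CH3 unit is cut back to methylboronic ester 7 and (S)-2-methyloxirane 6. A lithiated terminal epoxide adds to boron and the methyl group migrates with opening of the ring, so one operation sets the boron-bearing centre relative to the purchased carbinol centre. An α-lithiated carbamate of a 2-silyloxypropanol would put lithium β to a silyloxy group and invite elimination. In the epoxide the β-oxygen is itself the leaving group of the migration.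

**Aryl bromide.** 5 is the benzyl ether of resorcinol 4, obtained from dimethyl ether 3. The second ring methyl of 3 is the reduced formyl group of aldehyde 2, introduced into bromide 1. In 1 bromine is already meta to both oxygens, a pattern that electrophilic bromination cannot produce, and the two free positions are equivalent.

## Roads not taken

**Alternative 1:** The side chain is cut between the benzylic and carbinol carbons, together with an acetal C–O bond. Irradiation of 6-ethylbenzaldehyde A2 would give a hydroxy-o-quinodimethane, and a chiral titanium–diol Lewis acid would have to guide its hetero-Diels–Alder addition to acetaldehyde A3, giving lactol A1. A1 is the ring-closed form of a protected relative of 15. The formyl carbon is already at C4a, and both side-chain centres and their C–C bond arise in one step. This road is clearly shorter than the chosen one and needs no organolithium or boron chemistry. Its weak points lie in the key step itself. An unactivated, monodentate aliphatic aldehyde is a poor heterodienophile for a photoenol and a poor ligand for the chiral Lewis acid. The trans relationship of the two methyl groups needs a single dienol geometry and a single endo/exo approach. Nothing in A2 helps either the relative or the absolute configuration. Against the step economy of this road, the chosen plan sets stereochemical certainty: both centres of 10 come from enantiopure 6 by stereospecific steps, and the coupling transfers them unchanged.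

**Alternative 2:** Ring A itself is cut at C4a–C5. An amine base would enolise diketo-dioxinone A5, the dioxinone carbon would add to the side-chain ketone, and dehydration would aromatise to benzodioxinone A4. The merit is real: all six substituents are written into the chain, and the ring arrives with C7–OH free and the C8a oxygen and C4a carbon tied up together. That is a cleaner differentiation of the two phenols than the chosen plan offers. The chosen plan does not need it, since only the C8a hydroxyl of 15 can lactonise. The weak points are three. The benzylic stereocentre of A5 sits α to the reacting ketone and is exposed to enolisation under the very base that triggers the aldol. The trimethylated triketide A5 is a long linear assembly with competing pyrone-forming cyclisations. A4 carries C4a at the acid oxidation level, so extra redox steps are needed before ring B can be made. The chosen plan buys ring A and never places a carbonyl next to the benzylic centre.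

**Alternative 3:** Only the C2′–CH3 bond is cut. Pyranone A7 would be O-silylated to a 4-silyloxypyrylium ion, and a methyl Grignard reagent with a chiral copper–diphosphine catalyst would add at the unsubstituted α-carbon, giving bis-silyl ether A6. The attraction is a flat, achiral ring C precursor and late-stage access to either C2′ epimer, a flexibility the chosen plan lacks. For this target the risks are high. The pyrylium ion is conjugated to a coumarin whose C4 and lactone carbonyl are competing sites for the organometallic. The catalyst alone must deliver C2′, because the side-chain centres are too remote to help. The road does not touch the C5–benzylic bond at all, so the hardest problem remains. In the chosen plan C2′ comes from 16 with no selectivity to win.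

Key step: step 6

Assumptions: 1, 6, 7, 16 and 19 are taken as purchasable. β-Diketones 26 and 27 are drawn in the keto form although they will be largely enolised.

## Route

Step 1
Reactants: 1 5-bromo-1,3-dimethoxy-2-methylbenzene
Product: 2 6-bromo-2,4-dimethoxy-3-methylbenzaldehyde
Conditions: POCl3, DMF, 0 °C to 90 °C; then aq. NaOAc
Reagents that add atoms: N,N-dimethylformamide, CN(C)C=O; water, O
Why: Vilsmeier–Haack formylation; the two free positions are equivalent and each is ortho to one methoxy group and para to the other, so only this aldehyde can form, and the bromine slows a second formylation.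

Step 2
Reactants: 2 6-bromo-2,4-dimethoxy-3-methylbenzaldehyde
Product: 3 1-bromo-3,5-dimethoxy-2,4-dimethylbenzene
Conditions: Et3SiH, CF3CO2H, CH2Cl2, 0 °C to rt
Reagents that add atoms: none
Why: Ionic hydrogenation; the protonated aldehyde and then the benzylic cation, stabilised by ortho and para methoxy groups, each accept hydride from the silane, and the aryl bromide is inert.

Step 3
Reactants: 3 1-bromo-3,5-dimethoxy-2,4-dimethylbenzene
Product: 4 5-bromo-2,4-dimethylbenzene-1,3-diol
Conditions: BBr3, CH2Cl2, −78 °C to rt; then H2O
Reagents that add atoms: none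
Why: Lewis-acid cleavage of aryl methyl ethers, carried out before any stereocentre or silyl ether exists.

Step 4
Reactants: 4 5-bromo-2,4-dimethylbenzene-1,3-diol
Product: 5 1,3-bis(benzyloxy)-5-bromo-2,4-dimethylbenzene
Conditions: BnBr, K2CO3, DMF, 60 °C
Reagents that add atoms: benzyl bromide, BrCc1ccccc1
Why: Williamson etherification; benzyl ethers keep the oxygen donors needed in step 6 and can later be removed by neutral hydrogenolysis.

Step 5
Reactants: 6 (S)-2-methyloxirane; 7 2,4,4,5,5-pentamethyl-1,3,2-dioxaborolane
Product: 10 2-[(2S,3S)-3-(tert-butyldimethylsilyloxy)butan-2-yl]-4,4,5,5-tetramethyl-1,3,2-dioxaborolane, via lithiated epoxide 8 (not isolated), via epoxy boronate complex 9 (not isolated)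
Conditions: lithium 2,2,6,6-tetramethylpiperidide, THF, −30 °C, 6 and 7 premixed; then TBSOTf, −78 °C to rt
Reagents that add atoms: tert-butyldimethylsilyl trifluoromethanesulfonate, CC(C)(C)[Si](C)(C)OS(=O)(=O)C(F)(F)F
Why: Homologation of a boronic ester with a lithiated terminal epoxide: the hindered amide removes the ring hydrogen trans to the methyl group, 8 is captured by 7 with retention, and silyl-triflate activation of the epoxide oxygen of 9 drives 1,2-migration of methyl from boron with inversion at the carbenoid carbon. The carbinol centre is that of 6 and is not touched, so trans lithiation plus inversion fixes the boron-bearing centre as S, syn to the silyloxy group; silylation in the same event blocks boron–oxygen elimination to butene.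

Step 6
Reactants: 5 1,3-bis(benzyloxy)-5-bromo-2,4-dimethylbenzene; 10 2-[(2S,3S)-3-(tert-butyldimethylsilyloxy)butan-2-yl]-4,4,5,5-tetramethyl-1,3,2-dioxaborolane
Product: 13 1,3-bis(benzyloxy)-5-[(2R,3S)-3-(tert-butyldimethylsilyloxy)butan-2-yl]-2,4-dimethylbenzene, via aryllithium 11 (not isolated), via aryl alkyl boronate complex 12 (not isolated)
Conditions: 5, n-BuLi, THF, −78 °C; then 10, −78 °C; then NBS (1.05 equiv), THF, −78 °C to rt
Reagents that add atoms: none
Why: Bromine–lithium exchange gives 11, which adds to boron of 10 to form the tetracoordinate boronate 12. N-Bromosuccinimide then attacks the aryl ring of 12 at its only unsubstituted carbon (the future C4a), which is ortho to boron, ortho to one benzyloxy group and para to the other. The resulting cyclohexadienyl cation carries positive charge on the boron-bearing carbon, the secondary alkyl group shifts from boron to that carbon in a concerted 1,2-migration, and loss of bromide and the boryl group from the two adjacent sp3 carbons restores the arene. The closest known reaction type is the transition-metal-free, enantiospecific coupling of secondary boronic esters with electron-rich aryllithiums bearing meta alkoxy groups, triggered by an electrophilic bromine source. No ring is closed and no stereocentre is created: the benzylic centre is carried over with retention because the migrating carbon stays bonded to boron until it bonds to the ring, and the carbinol centre is a spectator. The step needs the electrophile to attack the ring and not the C–B bond, which the two oxygen donors secure, and to attack the C–H carbon and not the methyl-bearing carbons, which is favoured because that carbon is the least hindered and doubly activated. No alkyl–metal species with β-hydrogens is formed, so the branched chain cannot isomerise, and at −78 °C the β-silyloxy group is too poor a leaving group to be eliminated from 12. A small excess of the bromine source at low temperature limits bromination of 13 at the same ring position.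

Step 7
Reactants: 13 1,3-bis(benzyloxy)-5-[(2R,3S)-3-(tert-butyldimethylsilyloxy)butan-2-yl]-2,4-dimethylbenzene
Product: 14 5-[(2R,3S)-3-(tert-butyldimethylsilyloxy)butan-2-yl]-2,4-dimethylbenzene-1,3-diol
Conditions: H2 (1 atm), Pd/C, EtOAc, rt
Reagents that add atoms: none
Why: Hydrogenolysis of benzyl aryl ethers; the silyl ether, the benzylic C–C bond and both stereocentres are inert under neutral conditions in ethyl acetate.

Step 8
Reactants: 14 5-[(2R,3S)-3-(tert-butyldimethylsilyloxy)butan-2-yl]-2,4-dimethylbenzene-1,3-diol
Product: 15 6-[(2R,3S)-3-(tert-butyldimethylsilyloxy)butan-2-yl]-2,4-dihydroxy-3,5-dimethylbenzaldehyde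
Conditions: MgCl2, Et3N, (CH2O)n, MeCN, reflux
Reagents that add atoms: formaldehyde (as paraformaldehyde), C=O
Why: Magnesium-mediated ortho-formylation (Casnati–Skattebøl): the magnesium phenoxide delivers formaldehyde to the ortho carbon and a second formaldehyde oxidises the benzylic alkoxide. Only one ring position is free, and the basic, non-nucleophilic medium spares the silyl ether.

Step 9
Reactants: 16 (R)-3-hydroxybutanoic acid
Product: 18 (R)-3-(tert-butyldimethylsilyloxy)butanoic acid, via bis-silylated acid 17 (not isolated)
Conditions: TBSCl, imidazole, DMF, rt; then K2CO3, MeOH–THF–H2O, rt; citric acid to pH 4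
Reagents that add atoms: tert-butyldimethylsilyl chloride, CC(C)(C)[Si](C)(C)Cl
Why: Exhaustive silylation followed by selective hydrolysis of the labile silyl ester; the stereocentre is not involved.

Step 10
Reactants: 18 (R)-3-(tert-butyldimethylsilyloxy)butanoic acid; 19 2,2,6-trimethyl-4H-1,3-dioxin-4-one
Product: 22 6-[(4R)-4-(tert-butyldimethylsilyloxy)-2-oxopentyl]-2,2-dimethyl-4H-1,3-dioxin-4-one, via acyl imidazole 20 (not isolated), via dioxinone dienolate 21 (not isolated)
Conditions: 18, CDI, THF, rt; added to 21 [from 19, LiN(SiMe3)2 (2.2 equiv), THF, −78 °C]; −78 °C to −20 °C; aq. NH4Cl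
Reagents that add atoms: none
Why: Crossed Claisen acylation of the vinylogous dioxinone enolate at its terminal carbon by an acyl imidazole; the second equivalent of enolate absorbs the acidity of the product, and acyl transfer is faster than enolisation of 20.

Step 11
Reactants: 22 6-[(4R)-4-(tert-butyldimethylsilyloxy)-2-oxopentyl]-2,2-dimethyl-4H-1,3-dioxin-4-one
Product: 24 6-[(2R)-2-(tert-butyldimethylsilyloxy)propyl]-4-hydroxy-2H-pyran-2-one, via acylketene 23 (not isolated)
Conditions: toluene, 110 °C
Reagents that add atoms: none
Why: Retro-hetero-Diels–Alder loss of acetone gives acylketene 23, which is trapped by the enol oxygen of the side-chain ketone to close the 4-hydroxy-2-pyrone.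

Step 12
Reactants: 15 6-[(2R,3S)-3-(tert-butyldimethylsilyloxy)butan-2-yl]-2,4-dihydroxy-3,5-dimethylbenzaldehyde; 24 6-[(2R)-2-(tert-butyldimethylsilyloxy)propyl]-4-hydroxy-2H-pyran-2-one
Product: 26 5-[(2R,3S)-3-(tert-butyldimethylsilyloxy)butan-2-yl]-3-[(5R)-5-(tert-butyldimethylsilyloxy)-3-oxohexanoyl]-7-hydroxy-6,8-dimethyl-2H-chromen-2-one, via benzylidene pyrandione 25 (not isolated)
Conditions: piperidine (cat.), AcOH (cat.), EtOH, reflux
Reagents that add atoms: none
Why: Knoevenagel condensation at C3 of the 4-hydroxypyrone followed by translactonisation: the ortho phenol of 25 attacks the pyrone lactone carbonyl, closing ring B and releasing the pyrone ring as a β-diketone chain, the known outcome for salicylaldehydes with 4-hydroxy-6-alkyl-2-pyrones. The C7 hydroxyl is para to the aldehyde and cannot lactonise.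

Step 13
Reactants: 26 5-[(2R,3S)-3-(tert-butyldimethylsilyloxy)butan-2-yl]-3-[(5R)-5-(tert-butyldimethylsilyloxy)-3-oxohexanoyl]-7-hydroxy-6,8-dimethyl-2H-chromen-2-one
Product: 28 7-hydroxy-5-[(2R,3S)-3-hydroxybutan-2-yl]-6,8-dimethyl-3-[(2R)-2-methyl-4-oxo-3,4-dihydro-2H-pyran-6-yl]-2H-chromen-2-one, via desilylated hydroxy diketone 27 (not isolated)
Conditions: aq. HF (48%), MeCN, 0 °C to rt; then TsOH·H2O (cat.), rt
Reagents that add atoms: none
Why: Fluoride-assisted acidic desilylation frees both alcohols; the δ-hydroxyl of 27 adds to the coumarin-bound carbonyl (the only six-membered closure) and acid-catalysed dehydration gives the dihydropyranone. No base is present, so C2′ cannot be lost by retro-oxa-Michael opening.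

## Compound list

1 | 5-bromo-1,3-dimethoxy-2-methylbenzene | COc1cc(Br)cc(OC)c1C | starting material
2 | 6-bromo-2,4-dimethoxy-3-methylbenzaldehyde | COc1cc(Br)c(C=O)c(OC)c1C | intermediate
3 | 1-bromo-3,5-dimethoxy-2,4-dimethylbenzene | COc1cc(Br)c(C)c(OC)c1C | intermediate
4 | 5-bromo-2,4-dimethylbenzene-1,3-diol | Cc1c(O)cc(Br)c(C)c1O | intermediate
5 | 1,3-bis(benzyloxy)-5-bromo-2,4-dimethylbenzene | Cc1c(OCc2ccccc2)cc(Br)c(C)c1OCc1ccccc1 | intermediate
6 | (S)-2-methyloxirane | C[C@@H]1OC1 | starting material
7 | 2,4,4,5,5-pentamethyl-1,3,2-dioxaborolane (methylboronic acid pinacol ester) | CB1OC(C)(C)C(C)(C)O1 | starting material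
8 | [(2S,3S)-3-methyloxiran-2-yl]lithium | C[C@@H]1O[C@H]1[Li] | intermediate (not isolated)
9 | lithium methyl[(2S,3S)-3-methyloxiran-2-yl](pinacolato)borate | [Li+].C[C@@H]1O[C@H]1[B-]1(C)OC(C)(C)C(C)(C)O1 | intermediate (not isolated)
10 | 2-[(2S,3S)-3-(tert-butyldimethylsilyloxy)butan-2-yl]-4,4,5,5-tetramethyl-1,3,2-dioxaborolane | CC1(C)OB(OC1(C)C)[C@@H](C)[C@H](C)O[Si](C)(C)C(C)(C)C | intermediate
11 | [3,5-bis(benzyloxy)-2,4-dimethylphenyl]lithium | [Li]c1cc(OCc2ccccc2)c(C)c(OCc2ccccc2)c1C | intermediate (not isolated)
12 | lithium [3,5-bis(benzyloxy)-2,4-dimethylphenyl][(2S,3S)-3-(tert-butyldimethylsilyloxy)butan-2-yl](pinacolato)borate | [Li+].Cc1c(OCc2ccccc2)cc([B-]2(OC(C)(C)C(C)(C)O2)[C@@H](C)[C@H](C)O[Si](C)(C)C(C)(C)C)c(C)c1OCc1ccccc1 | intermediate (not isolated)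
13 | 1,3-bis(benzyloxy)-5-[(2R,3S)-3-(tert-butyldimethylsilyloxy)butan-2-yl]-2,4-dimethylbenzene | Cc1c(OCc2ccccc2)cc([C@@H](C)[C@H](C)O[Si](C)(C)C(C)(C)C)c(C)c1OCc1ccccc1 | intermediate
14 | 5-[(2R,3S)-3-(tert-butyldimethylsilyloxy)butan-2-yl]-2,4-dimethylbenzene-1,3-diol | Cc1c(O)cc([C@@H](C)[C@H](C)O[Si](C)(C)C(C)(C)C)c(C)c1O | intermediate
15 | 6-[(2R,3S)-3-(tert-butyldimethylsilyloxy)butan-2-yl]-2,4-dihydroxy-3,5-dimethylbenzaldehyde | Cc1c(O)c(C=O)c([C@@H](C)[C@H](C)O[Si](C)(C)C(C)(C)C)c(C)c1O | intermediate
16 | (R)-3-hydroxybutanoic acid | C[C@@H](O)CC(=O)O | starting material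
17 | tert-butyldimethylsilyl (R)-3-(tert-butyldimethylsilyloxy)butanoate | C[C@@H](O[Si](C)(C)C(C)(C)C)CC(=O)O[Si](C)(C)C(C)(C)C | intermediate (not isolated)
18 | (R)-3-(tert-butyldimethylsilyloxy)butanoic acid | C[C@@H](O[Si](C)(C)C(C)(C)C)CC(=O)O | intermediate
19 | 2,2,6-trimethyl-4H-1,3-dioxin-4-one | CC1=CC(=O)OC(C)(C)O1 | starting material
20 | 1-[(3R)-3-(tert-butyldimethylsilyloxy)butanoyl]-1H-imidazole | C[C@@H](O[Si](C)(C)C(C)(C)C)CC(=O)n1ccnc1 | intermediate (not isolated)
21 | lithium 2,2-dimethyl-6-methylidene-6H-1,3-dioxin-4-olate | [Li+].C=C1C=C([O-])OC(C)(C)O1 | intermediate (not isolated)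
22 | 6-[(4R)-4-(tert-butyldimethylsilyloxy)-2-oxopentyl]-2,2-dimethyl-4H-1,3-dioxin-4-one | C[C@@H](O[Si](C)(C)C(C)(C)C)CC(=O)CC1=CC(=O)OC(C)(C)O1 | intermediate
23 | (7R)-7-(tert-butyldimethylsilyloxy)oct-1-ene-1,3,5-trione | C[C@@H](O[Si](C)(C)C(C)(C)C)CC(=O)CC(=O)C=C=O | intermediate (not isolated)
24 | 6-[(2R)-2-(tert-butyldimethylsilyloxy)propyl]-4-hydroxy-2H-pyran-2-one | C[C@@H](O[Si](C)(C)C(C)(C)C)Cc1cc(O)cc(=O)o1 | intermediate
25 | 3-({6-[(2R,3S)-3-(tert-butyldimethylsilyloxy)butan-2-yl]-2,4-dihydroxy-3,5-dimethylphenyl}methylidene)-6-[(2R)-2-(tert-butyldimethylsilyloxy)propyl]-2H-pyran-2,4(3H)-dione (alkene geometry not defined) | C[C@@H](O[Si](C)(C)C(C)(C)C)CC1=CC(=O)C(=Cc2c(O)c(C)c(O)c(C)c2[C@@H](C)[C@H](C)O[Si](C)(C)C(C)(C)C)C(=O)O1 | intermediate (not isolated)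
26 | 5-[(2R,3S)-3-(tert-butyldimethylsilyloxy)butan-2-yl]-3-[(5R)-5-(tert-butyldimethylsilyloxy)-3-oxohexanoyl]-7-hydroxy-6,8-dimethyl-2H-chromen-2-one | Cc1c(O)c(C)c2oc(=O)c(C(=O)CC(=O)C[C@@H](C)O[Si](C)(C)C(C)(C)C)cc2c1[C@@H](C)[C@H](C)O[Si](C)(C)C(C)(C)C | intermediate
27 | 7-hydroxy-5-[(2R,3S)-3-hydroxybutan-2-yl]-3-[(5R)-5-hydroxy-3-oxohexanoyl]-6,8-dimethyl-2H-chromen-2-one | Cc1c(O)c(C)c2oc(=O)c(C(=O)CC(=O)C[C@@H](C)O)cc2c1[C@@H](C)[C@H](C)O | intermediate (not isolated)
28 | 7-hydroxy-5-[(2R,3S)-3-hydroxybutan-2-yl]-6,8-dimethyl-3-[(2R)-2-methyl-4-oxo-3,4-dihydro-2H-pyran-6-yl]-2H-chromen-2-one | Cc1c(O)c(C)c2oc(=O)c(C3=CC(=O)C[C@@H](C)O3)cc2c1[C@@H](C)[C@H](C)O | target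

## Step count and risks

Total: 13 steps. Longest linear sequence: 9 steps (steps 1, 2, 3, 4, 6, 7, 8, 12, 13).

**Step 6 (key step).** The main risks are these:
- Boronate formation between an ortho-methyl aryllithium and a β-branched secondary boronic ester may be slow or incomplete, which leaves aryllithium to be quenched or brominated.
- The silyloxide may be eliminated from the boronate if the mixture has to be warmed.
- The electrophile may attack the C–B bond or a methyl-bearing ring carbon.
- The product may be brominated further at its last ring C–H.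

Fallback, setting out from 5 and returning at 13, builds the benzylic centre by hydroxyl-directed hydrogenation instead of boron migration. Bromine–lithium exchange of 5 and acylation with (2S)-2-(tert-butyldimethylsilyloxy)-N-methoxy-N-methylpropanamide F1 (from ethyl (S)-lactate by silylation and aminolysis) would give (2S)-1-[3,5-bis(benzyloxy)-2,4-dimethylphenyl]-2-(tert-butyldimethylsilyloxy)propan-1-one F2. Wittig methylenation with Ph3P=CH2 would give tert-butyl({(2S)-3-[3,5-bis(benzyloxy)-2,4-dimethylphenyl]but-3-en-2-yl}oxy)dimethylsilane F3, and Bu4NF would free (2S)-3-[3,5-bis(benzyloxy)-2,4-dimethylphenyl]but-3-en-2-ol F4. Hydrogenation with the cationic catalyst [Rh(nbd)(dppb)]BF4 in CH2Cl2 should deliver hydrogen to the face held by the hydroxyl, in the conformer that keeps the carbinol hydrogen next to the aryl group. The expected product is the threo alcohol (2S,3R)-3-[3,5-bis(benzyloxy)-2,4-dimethylphenyl]butan-2-ol F5, and TBSCl/imidazole then gives 13.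

**Step 5.** The lithiated epoxide may decompose by carbenoid pathways before boron captures it. Methyl is a slow migrating group, so the β-oxido boronate may lose boron and oxygen to give butene before silylation. Trans selectivity of the lithiation may erode. Fallback: it uses neither 6 nor 7, sets out from commercial (S)-but-3-yn-2-ol F6 and returns at 10. Copper-catalysed internal-selective protoboration (B2pin2, MeOH, (SIMes)CuCl, NaOt-Bu, THF) would give (2S)-3-(4,4,5,5-tetramethyl-1,3,2-dioxaborolan-2-yl)but-3-en-2-ol F7. Hydroxyl-directed hydrogenation with [Rh(nbd)(dppb)]BF4, by the same conformational argument as above, should give (2S,3S)-3-(4,4,5,5-tetramethyl-1,3,2-dioxaborolan-2-yl)butan-2-ol F8, and TBSCl/imidazole gives 10.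

**Step 12.** Condensation at a di-ortho-substituted aldehyde deactivated by a para hydroxyl may be sluggish. A second pyrone may add in conjugate fashion to the benzylidene intermediate before the phenol closes ring B. Fallback, setting out from 22 and 15 and returning at 28, forms ring C before ring B. Heating 22 with MeOH in toluene would trap the acylketene as methyl (7R)-7-(tert-butyldimethylsilyloxy)-3,5-dioxooctanoate F9. Aqueous HF in MeCN followed by catalytic TsOH would give methyl 2-[(2R)-2-methyl-4-oxo-3,4-dihydro-2H-pyran-6-yl]acetate F10. Its vinylogously activated methylene would undergo Knoevenagel condensation and lactonisation with 15 (piperidine, AcOH, EtOH), giving 5-[(2R,3S)-3-(tert-butyldimethylsilyloxy)butan-2-yl]-7-hydroxy-6,8-dimethyl-3-[(2R)-2-methyl-4-oxo-3,4-dihydro-2H-pyran-6-yl]-2H-chromen-2-one F11. Aqueous HF in MeCN then gives 28.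

**Step 8.** Formylation at a position flanked by the branched side chain may stop at the hydroxymethyl stage, or the benzylic intermediate may alkylate a second arene. Fallback, setting out from 13 and returning at 15, installs the carbon through a halogen. NBS in MeCN at 0 °C would brominate the single free position to give 1,5-bis(benzyloxy)-2-bromo-3-[(2R,3S)-3-(tert-butyldimethylsilyloxy)butan-2-yl]-4,6-dimethylbenzene F12. n-BuLi and then DMF would give 2,4-bis(benzyloxy)-6-[(2R,3S)-3-(tert-butyldimethylsilyloxy)butan-2-yl]-3,5-dimethylbenzaldehyde F13. Hydrogenolysis (H2, Pd/C, EtOAc, uptake limited to two equivalents) gives 15.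

## Further compounds

F1 | step 6 | (2S)-2-(tert-butyldimethylsilyloxy)-N-methoxy-N-methylpropanamide | C[C@H](O[Si](C)(C)C(C)(C)C)C(=O)N(C)OC
F2 | step 6 | (2S)-1-[3,5-bis(benzyloxy)-2,4-dimethylphenyl]-2-(tert-butyldimethylsilyloxy)propan-1-one | Cc1c(OCc2ccccc2)cc(C(=O)[C@H](C)O[Si](C)(C)C(C)(C)C)c(C)c1OCc1ccccc1
F3 | step 6 | tert-butyl({(2S)-3-[3,5-bis(benzyloxy)-2,4-dimethylphenyl]but-3-en-2-yl}oxy)dimethylsilane | Cc1c(OCc2ccccc2)cc(C(=C)[C@H](C)O[Si](C)(C)C(C)(C)C)c(C)c1OCc1ccccc1
F4 | step 6 | (2S)-3-[3,5-bis(benzyloxy)-2,4-dimethylphenyl]but-3-en-2-ol | Cc1c(OCc2ccccc2)cc(C(=C)[C@H](C)O)c(C)c1OCc1ccccc1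
F5 | step 6 | (2S,3R)-3-[3,5-bis(benzyloxy)-2,4-dimethylphenyl]butan-2-ol | Cc1c(OCc2ccccc2)cc([C@@H](C)[C@H](C)O)c(C)c1OCc1ccccc1
F6 | step 5 | (S)-but-3-yn-2-ol | C#C[C@H](C)O
F7 | step 5 | (2S)-3-(4,4,5,5-tetramethyl-1,3,2-dioxaborolan-2-yl)but-3-en-2-ol | C=C(B1OC(C)(C)C(C)(C)O1)[C@H](C)O
F8 | step 5 | (2S,3S)-3-(4,4,5,5-tetramethyl-1,3,2-dioxaborolan-2-yl)butan-2-ol | CC1(C)OB(OC1(C)C)[C@@H](C)[C@H](C)O
F9 | step 12 | methyl (7R)-7-(tert-butyldimethylsilyloxy)-3,5-dioxooctanoate | COC(=O)CC(=O)CC(=O)C[C@@H](C)O[Si](C)(C)C(C)(C)C
F10 | step 12 | methyl 2-[(2R)-2-methyl-4-oxo-3,4-dihydro-2H-pyran-6-yl]acetate | COC(=O)CC1=CC(=O)C[C@@H](C)O1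
F11 | step 12 | 5-[(2R,3S)-3-(tert-butyldimethylsilyloxy)butan-2-yl]-7-hydroxy-6,8-dimethyl-3-[(2R)-2-methyl-4-oxo-3,4-dihydro-2H-pyran-6-yl]-2H-chromen-2-one | Cc1c(O)c(C)c2oc(=O)c(C3=CC(=O)C[C@@H](C)O3)cc2c1[C@@H](C)[C@H](C)O[Si](C)(C)C(C)(C)C
F12 | step 8 | 1,5-bis(benzyloxy)-2-bromo-3-[(2R,3S)-3-(tert-butyldimethylsilyloxy)butan-2-yl]-4,6-dimethylbenzene | Cc1c(OCc2ccccc2)c(Br)c([C@@H](C)[C@H](C)O[Si](C)(C)C(C)(C)C)c(C)c1OCc1ccccc1
F13 | step 8 | 2,4-bis(benzyloxy)-6-[(2R,3S)-3-(tert-butyldimethylsilyloxy)butan-2-yl]-3,5-dimethylbenzaldehyde | Cc1c(OCc2ccccc2)c(C=O)c([C@@H](C)[C@H](C)O[Si](C)(C)C(C)(C)C)c(C)c1OCc1ccccc1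
A1 | alternative 1 | (3S,4R)-6,8-bis(methoxymethoxy)-3,4,5,7-tetramethylisochroman-1-ol (either configuration at C1) | Cc1c(OCOC)c(C)c(OCOC)c2c1[C@@H](C)[C@H](C)OC2O
A2 | alternative 1 | 6-ethyl-2,4-bis(methoxymethoxy)-3,5-dimethylbenzaldehyde | CCc1c(C)c(OCOC)c(C)c(OCOC)c1C=O
A3 | alternative 1 | acetaldehyde | CC=O
A4 | alternative 2 | 7-hydroxy-2,2,6,8-tetramethyl-5-[(2R,3S)-3-(tert-butyldimethylsilyloxy)butan-2-yl]-4H-1,3-benzodioxin-4-one | CC1(C)OC(=O)c2c(O1)c(C)c(O)c(C)c2[C@@H](C)[C@H](C)O[Si](C)(C)C(C)(C)C
A5 | alternative 2 | 6-[(6S,7S)-7-(tert-butyldimethylsilyloxy)-4,6-dimethyl-3,5-dioxooctan-2-yl]-2,2-dimethyl-4H-1,3-dioxin-4-one (C2 and C4 of the chain not defined) | CC1(C)OC(=O)C=C(O1)C(C)C(=O)C(C)C(=O)[C@@H](C)[C@H](C)O[Si](C)(C)C(C)(C)C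
A6 | alternative 3 | 7-(tert-butyldimethylsilyloxy)-5-[(2R,3S)-3-(tert-butyldimethylsilyloxy)butan-2-yl]-6,8-dimethyl-3-[(2R)-2-methyl-4-oxo-3,4-dihydro-2H-pyran-6-yl]-2H-chromen-2-one | Cc1c(O[Si](C)(C)C(C)(C)C)c(C)c2oc(=O)c(C3=CC(=O)C[C@@H](C)O3)cc2c1[C@@H](C)[C@H](C)O[Si](C)(C)C(C)(C)C
A7 | alternative 3 | 7-(tert-butyldimethylsilyloxy)-5-[(2R,3S)-3-(tert-butyldimethylsilyloxy)butan-2-yl]-6,8-dimethyl-3-(4-oxo-4H-pyran-2-yl)-2H-chromen-2-one | Cc1c(O[Si](C)(C)C(C)(C)C)c(C)c2oc(=O)c(-c3cc(=O)cco3)cc2c1[C@@H](C)[C@H](C)O[Si](C)(C)C(C)(C)C
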